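**Plan**

Numbering (phenanthrene type): ring C is C1(=O), C2(OMe), C3(N), C4(Me)(O), C4a=C10a; ring B adds C10H2 and C9(=O); ring A is C4b to C8a; C2' is the aminal carbon of the pyrrolidine.
Cuts, from the target backwards: O8–CH3; C9–C8a (acylation of ring A) and C9–C10 (one-carbon homologation of a C10a carboxyl); O4–C2' (aminal, from a proline carboxyl); last, C4–C4a and C1–C10a together.
The double cut is open because O–C4(Me)–C3(N)=C2(OMe)–C1(=O) of ring C is a 4-amino-3-methoxy-5-methylbutenolide with its C1–O bond broken. The lactone oxygen is the C4 oxygen and the lactone carbonyl is C1, so the C5 anion of the butenolide and an aryl alkynoate (C4a, C10a) assemble ring C.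
Forward order: butenolide with N3 already inside a D-proline unit; ring C (ring A arrives on the alkynoate); oxazolidine O4–C2'; ring B; C8 phenol.
Stereochemistry: C4 (R) is set in the ring C annulation under control of the D-proline centre (the lactate centre is lost on enolisation); C2' (S) is set by C4 at aminal closure, when the proline centre is destroyed.

Key step: step 6

Assumption: the target is handled as the C9-keto/C10-methylene tautomer that is drawn (the form the ring B acylation delivers), and its aminal configuration (H-2' cis to the C4 methyl) is taken to be the one that C4 imposes on ring closure.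

**Route**

Step 1
Reactants: 1 ethyl (S)-lactate; 2 methoxyacetyl chloride
Product: 3 ethyl (2S)-2-(methoxyacetoxy)propanoate
Conditions: pyridine, CH2Cl2, 0 °C → rt
Reagents that add atoms: none
Why: Acylation of the secondary hydroxyl by an acid chloride with pyridine as base is a routine esterification that does not touch the lactate centre.

Step 2
Reactants: 3 ethyl (2S)-2-(methoxyacetoxy)propanoate
Product: 4 (5S)-4-hydroxy-3-methoxy-5-methylfuran-2(5H)-one (3-methoxy-5-methyltetronic acid)
Conditions: LiN(SiMe3)2 (2.2 equiv), THF, −78 → 0 °C; aq. HCl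
Reagents that add atoms: none
Why: Dieckmann condensation of an α-acyloxy ester, in which the methoxyacetate enolate attacks the ethyl ester to close the five-membered ring and deprotonation of the acidic tetronic acid by the second equivalent of base drives it to completion; partial loss of configuration at C5 would be harmless because that centre is erased in step 6.

Step 3
Reactants: 4 (5S)-4-hydroxy-3-methoxy-5-methylfuran-2(5H)-one; 5 D-proline benzyl ester hydrochloride
Product: 7 N-[(5S)-3-methoxy-5-methyl-2-oxo-2,5-dihydrofuran-4-yl]-D-proline benzyl ester, via vinyl triflate 6 (not isolated)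
Conditions: Tf2O, iPr2NEt, CH2Cl2, −78 °C; then 5, iPr2NEt, −78 °C → rt
Reagents that add atoms: none
Why: O-Triflation of the vinylogous acid followed by addition–elimination (vinylogous acyl substitution) of the secondary amine at C4 of the butenolide gives the vinylogous carbamate, the triflate being used because a proline ester is expected to be too sluggish for direct condensation with a 3-alkoxytetronic acid.

Step 4
Reactants: 7 N-[(5S)-3-methoxy-5-methyl-2-oxo-2,5-dihydrofuran-4-yl]-D-proline benzyl ester
Product: 8 N-[(5S)-3-methoxy-5-methyl-2-oxo-2,5-dihydrofuran-4-yl]-D-proline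
Conditions: H2 (1 atm), 10% Pd/C, EtOAc, rt
Reagents that add atoms: none
Why: Hydrogenolysis of a benzyl ester over palladium is chemoselective here because the only alkene is the tetrasubstituted push–pull double bond of the butenolide, and freeing the acid now lets step 6 run on a carboxylate that is neither enolisable nor electrophilic.

Step 5
Reactants: 9 1-ethynyl-3,5-dimethoxybenzene
Product: 11 tert-butyl 3-(3,5-dimethoxyphenyl)prop-2-ynoate, via lithium acetylide 10 (not isolated)
Conditions: n-BuLi, THF, −78 °C; then Boc2O, −78 → 0 °C; AcOH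
Reagents that add atoms: di-tert-butyl dicarbonate (Boc2O), CC(C)(C)OC(=O)OC(=O)OC(C)(C)C
Why: Lithiation of the terminal alkyne and C-acylation of the acetylide by Boc2O (an alkoxycarbonylation) is the standard way to tert-butyl alkynoates.

Step 6
Reactants: 8 N-[(5S)-3-methoxy-5-methyl-2-oxo-2,5-dihydrofuran-4-yl]-D-proline; 11 tert-butyl 3-(3,5-dimethoxyphenyl)prop-2-ynoate
Product: 14 (2R)-1-[(6R)-4-(tert-butoxycarbonyl)-5-(3,5-dimethoxyphenyl)-6-hydroxy-2-methoxy-6-methyl-3-oxocyclohexa-1,4-dien-1-yl]pyrrolidine-2-carboxylic acid (ring C quinol acid; its C6 is C4 of the plan), via dilithium furanolate carboxylate 12 (not isolated), via dilithium allenolate adduct 13 (not isolated)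
Conditions: LiN(iPr)2 (2.1 equiv), THF–DMPU, −78 °C; then 11, −78 → −20 °C; AcOH
Reagents that add atoms: none
Why: Proposed new method: two equivalents of LiN(iPr)2 first make the lithium carboxylate and then remove H-5 of the butenolide, and the planar 2-oxidofuran 12 adds through C5 (the future C4) to the aryl-bearing alkyne carbon (C4a) to give allenolate 13, whose carbanionic carbon C10a attacks the lactone carbonyl C1 and expels the ring oxygen as the C4 alkoxide (a concerted [4+2] addition through a 7-oxanorbornadiene alkoxide would make the same two bonds). The closest known reactions are the γ-selective reactions of lithiated 4-(pyrrolidin-1-yl)butenolides that carry a chiral pyrrolidine, the Michael–Dieckmann annulations of phthalide and other lactone anions in which the lactone oxygen ends as a ring hydroxyl, and the cycloadditions of 2-silyloxyfurans with alkynoates. Ring C, the only ring formed, closes by 6-exo-trig acyl substitution at C1, and the exchange of an ester-stabilised vinyl anion for a tertiary alkoxide makes the sequence downhill. The only new stereocentre, C4, is controlled by the D-proline centre: allylic 1,3-strain turns the C2' carboxylate out of the furanolate plane, in the rotamer with C2' beside C5 it covers the Si face of C5, and bond formation on the Re face gives 4R; DMPU keeps the lithium carboxylate solvated so that it shields and does not deliver the alkynoate, and the C4 epimer, a diastereomer, would be separated here. The step needs γ over α attack (secured by the fully substituted C3 and the vinylogous-urethane polarity), conjugate over carbonyl addition (secured by the tert-butyl ester) and C5-to-C4a regiochemistry (secured by the alkynoate polarity). The carboxyl is carried as its lithium salt because, unlike an ester, it leaves H-2' non-acidic and offers no acyl group to the C5 carbanion or the C4 alkoxide.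

Step 7
Reactants: 14 ring C quinol acid
Product: 16 (4R,2'S) aminal tert-butyl ester: ring C dienone with O4–C2' closed onto the pyrrolidine; C4a 3,5-dimethoxyphenyl; C10a CO2tBu, via pyrrolinium acetate 15 (not isolated)
Conditions: Pb(OAc)4 (1.2 equiv), MeCN, 0 °C → rt
Reagents that add atoms: none
Why: Oxidative decarboxylation of an α-amino acid by tetravalent lead, a standard entry to N,O-acetals from N-acylated amino acids, gives the pyrrolinium ion, which the C4 hydroxyl captures in the same closure by which amino alcohols and aldehydes form oxazolidines; the tethered oxygen reaches only the iminium face that leaves the pyrrolidine ring anti to the C4 methyl, so C2' should form as S with H-2' cis to that methyl, and because the aminal can reopen under acid any epimer would drain to this more stable isomer.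

Step 8
Reactants: 16 (4R,2'S) aminal tert-butyl ester
Product: 17 (4R,2'S) aminal C10a carboxylic acid
Conditions: CF3CO2H, CH2Cl2, 0 °C → rt
Reagents that add atoms: none
Why: Acidolysis of the tert-butyl ester (E1 loss of isobutene) frees the C10a carboxyl, while the N,O-aminal can at most open and reclose to the same favoured isomer and the quinol oxygen is now protected as part of that ring.

Step 9
Reactants: 17 (4R,2'S) aminal C10a carboxylic acid
Product: 19 (4R,2'S) aminal C10a diazomethyl ketone (C10a–CO–CHN2), via acid chloride 18 (not isolated)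
Conditions: 1-chloro-N,N,2-trimethylprop-1-en-1-amine, CH2Cl2, 0 °C; then CH2N2, Et3N, Et2O, 0 °C
Reagents that add atoms: diazomethane, C=[N+]=[N-]
Why: First stage of the Arndt–Eistert homologation, in which the chloroenamine makes the acid chloride under neutral conditions that spare the vinylogous amide and diazomethane is acylated on carbon to give the diazoketone, Et3N taking up HCl safely because the acid chloride has no α-hydrogen from which a ketene could form.

Step 10
Reactants: 19 (4R,2'S) aminal C10a diazomethyl ketone
Product: 21 (4R,2'S) aminal C10a acetic acid (C10a–CH2–CO2H), via vinylketene 20 (not isolated)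
Conditions: PhCO2Ag (cat.), Et3N, THF–H2O, rt, dark
Reagents that add atoms: water, O
Why: Silver-catalysed Wolff rearrangement, the second stage of the Arndt–Eistert homologation, in which loss of N2 with 1,2-shift of the C10a alkenyl group gives the ketene, which the large excess of water at room temperature should hydrate before it can cyclise onto the neighbouring aryl ring.

Step 11
Reactants: 21 (4R,2'S) aminal C10a acetic acid
Product: 23 (4R,2'S) 8-O-methyl ether of the target (tetracyclic 6,8-dimethoxy C9 ketone), via mixed trifluoroacetic anhydride 22 (not isolated)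
Conditions: (CF3CO)2O, CH2Cl2, 0 °C → rt; aq. NaHCO3
Reagents that add atoms: none
Why: Intramolecular Friedel–Crafts acylation through the mixed anhydride, in which the acyl carbon, held cis to the aryl ring across C4a=C10a, attacks the ring position that is ortho to one methoxy group and para to the other (the two ortho positions are equivalent by symmetry) and closes the six-membered ring B as the C9 ketone.

Step 12
Reactants: 23 (4R,2'S) 8-O-methyl ether of the target
Product: 24 CNP0528850.1
Conditions: BCl3, CH2Cl2, −78 → 0 °C; H2O
Reagents that add atoms: none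
Why: Chelation-directed ether cleavage, in which BCl3 bridges the C9 carbonyl and the peri C8 methoxy oxygen in a six-membered chelate and chloride removes only that methyl group, as in the selective 5-O-demethylation of 5,7-dimethoxychromones, where a methoxy group on the carbon next to the carbonyl (the counterpart of C2–OMe here) and one para to it (C6–OMe) survive.

**Compound list**

1 | ethyl (S)-lactate | CCOC(=O)[C@H](C)O | starting material
2 | methoxyacetyl chloride | COCC(=O)Cl | starting material
3 | ethyl (2S)-2-(methoxyacetoxy)propanoate | CCOC(=O)[C@H](C)OC(=O)COC | intermediate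
4 | (5S)-4-hydroxy-3-methoxy-5-methylfuran-2(5H)-one | COC1=C(O)[C@H](C)OC1=O | intermediate
5 | D-proline benzyl ester hydrochloride | O=C(OCc1ccccc1)[C@H]1CCCN1.Cl | starting material
6 | (5S)-3-methoxy-5-methyl-4-(trifluoromethanesulfonyloxy)furan-2(5H)-one | COC1=C(OS(=O)(=O)C(F)(F)F)[C@H](C)OC1=O | intermediate
7 | N-[(5S)-3-methoxy-5-methyl-2-oxo-2,5-dihydrofuran-4-yl]-D-proline benzyl ester | COC1=C(N2CCC[C@@H]2C(=O)OCc2ccccc2)[C@H](C)OC1=O | intermediate
8 | N-[(5S)-3-methoxy-5-methyl-2-oxo-2,5-dihydrofuran-4-yl]-D-proline | COC1=C(N2CCC[C@@H]2C(=O)O)[C@H](C)OC1=O | intermediate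
9 | 1-ethynyl-3,5-dimethoxybenzene | C#Cc1cc(OC)cc(OC)c1 | starting material
10 | lithium (3,5-dimethoxyphenyl)acetylide | [Li+].[C-]#Cc1cc(OC)cc(OC)c1 | intermediate
11 | tert-butyl 3-(3,5-dimethoxyphenyl)prop-2-ynoate | CC(C)(C)OC(=O)C#Cc1cc(OC)cc(OC)c1 | intermediate
12 | dilithium salt of 8: lithium (2R)-1-(3-methoxy-5-methyl-2-oxidofuran-4-yl)pyrrolidine-2-carboxylate | [Li+].[Li+].COc1c([O-])oc(C)c1N1CCC[C@@H]1C(=O)[O-] | intermediate
13 | dilithium allenolate: Michael adduct with the new C5–C(aryl) bond (5R), lactone intact, aryl-C=C=C(O−)OtBu side chain | [Li+].[Li+].COC1=C(N2CCC[C@@H]2C(=O)[O-])[C@](C)(OC1=O)C(c1cc(OC)cc(OC)c1)=C=C([O-])OC(C)(C)C | intermediate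
14 | (2R)-1-[(6R)-4-(tert-butoxycarbonyl)-5-(3,5-dimethoxyphenyl)-6-hydroxy-2-methoxy-6-methyl-3-oxocyclohexa-1,4-dien-1-yl]pyrrolidine-2-carboxylic acid | COC1=C(N2CCC[C@@H]2C(=O)O)[C@@](O)(C)C(c2cc(OC)cc(OC)c2)=C(C(=O)OC(C)(C)C)C1=O | intermediate
15 | 1-[(6R)-4-(tert-butoxycarbonyl)-5-(3,5-dimethoxyphenyl)-6-hydroxy-2-methoxy-6-methyl-3-oxocyclohexa-1,4-dien-1-yl]-3,4-dihydro-2H-pyrrol-1-ium acetate | COC1=C([N+]2=CCCC2)[C@@](O)(C)C(c2cc(OC)cc(OC)c2)=C(C(=O)OC(C)(C)C)C1=O.CC(=O)[O-] | intermediate
16 | (4R,2'S) aminal tert-butyl ester: ring C dienone (C1=O, C2 OMe, C4 Me) with the oxazolidine C3–N–C2'(H)–O–C4 fused to the pyrrolidine; C4a 3,5-dimethoxyphenyl; C10a CO2tBu | COC1=C2N3CCC[C@@H]3O[C@]2(C)C(c2cc(OC)cc(OC)c2)=C(C(=O)OC(C)(C)C)C1=O | intermediate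
17 | C10a carboxylic acid of 16 | COC1=C2N3CCC[C@@H]3O[C@]2(C)C(c2cc(OC)cc(OC)c2)=C(C(=O)O)C1=O | intermediate
18 | C10a carbonyl chloride of 17 | COC1=C2N3CCC[C@@H]3O[C@]2(C)C(c2cc(OC)cc(OC)c2)=C(C(=O)Cl)C1=O | intermediate
19 | C10a diazomethyl ketone (C10a–CO–CHN2) | COC1=C2N3CCC[C@@H]3O[C@]2(C)C(c2cc(OC)cc(OC)c2)=C(C(=O)C=[N+]=[N-])C1=O | intermediate
20 | C10a vinylketene (C10a–CH=C=O) | COC1=C2N3CCC[C@@H]3O[C@]2(C)C(c2cc(OC)cc(OC)c2)=C(C=C=O)C1=O | intermediate
21 | C10a acetic acid (C10a–CH2–CO2H) | COC1=C2N3CCC[C@@H]3O[C@]2(C)C(c2cc(OC)cc(OC)c2)=C(CC(=O)O)C1=O | intermediate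
22 | mixed anhydride of 21 with trifluoroacetic acid | COC1=C2N3CCC[C@@H]3O[C@]2(C)C(c2cc(OC)cc(OC)c2)=C(CC(=O)OC(=O)C(F)(F)F)C1=O | intermediate
23 | (4R,2'S) 8-O-methyl ether of the target: 2,6,8-trimethoxy-4-methyl-4,10-dihydrophenanthrene-1,9-dione with N3 and O4 bridged by C2' of the pyrrolidine | COC1=C2N3CCC[C@@H]3O[C@]2(C)C2=C(CC(=O)c3c(OC)cc(OC)cc32)C1=O | intermediate
24 | CNP0528850.1: (4R,2'S) 8-hydroxy-2,6-dimethoxy-4-methyl-4,10-dihydrophenanthrene-1,9-dione with N3 and O4 bridged by C2' of the pyrrolidine | COC1=C2N3CCC[C@@H]3O[C@]2(C)C2=C(CC(=O)c3c(O)cc(OC)cc32)C1=O | target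

**Count and risks**

Total steps: 12. Longest linear sequence: 11 steps (steps 1 to 4 and 6 to 12, from ethyl (S)-lactate); step 5 is a one-step branch.

1. Step 6 (proposed new method). What may go wrong: protonation of the allenolate by diisopropylamine before ring C closes, addition through C3 or to the ester carbonyl, or poor facial discrimination at C5 because the rotamer with C2' beside C3 reacts as well. Fallback with known chemistry, from 8 back to 14: 8 is silylated twice (TBSOTf, Et3N, CH2Cl2) to tert-butyldimethylsilyl (2R)-1-[5-(tert-butyldimethylsilyloxy)-4-methoxy-2-methylfuran-3-yl]pyrrolidine-2-carboxylate F1. Heating F1 with 11 in toluene should give, by Diels–Alder addition of the electron-rich 2-silyloxyfuran to the alkynoate with the same orientation and the same facial bias, the (1R,4R) 7-oxanorbornadiene adduct F2. HF·pyridine in THF then removes both silyl groups, and the bridgehead hemiketal collapses, opening the oxygen bridge to the C4 hydroxyl and C1 ketone of 14.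

2. Step 7. What may go wrong: oxidation of the dimethoxyphenyl ring or the enaminone by tetravalent lead in competition with decarboxylation, or capture of the iminium ion by acetate without ring closure. Fallback from 14 back to 16: the acid is coupled with N-hydroxypyridine-2-thione (carbodiimide, CH2Cl2, dark) to the Barton ester F3. Warming F3 in toluene in the dark should release CO2 by the radical chain and give the 2'-(pyridin-2-ylthio) N,S-acetal F4. AgOTf in CH2Cl2 then abstracts the thiolate, and the C4 hydroxyl closes the aminal to 16 without any oxidant.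

3. Step 10. What may go wrong: diversion of the ketene before hydration (cyclisation onto the adjacent aryl ring), giving mixtures of acid and ring-closed material. Fallback from 19 back to 23: 19 is heated with catalytic PhCO2Ag and Et3N in dry toluene so that ketene 20 meets no nucleophile. 6π-Electrocyclisation onto the ortho carbon of the aryl ring should give the cross-conjugated trienone F5, which restores ring A by shift of H-8a to C10 and is then 23. Ring B is in this case closed by electrocyclisation, and steps 10 and 11 fall away.

**Further compounds**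

F1 | step 6 | tert-butyldimethylsilyl (2R)-1-[5-(tert-butyldimethylsilyloxy)-4-methoxy-2-methylfuran-3-yl]pyrrolidine-2-carboxylate | COc1c(O[Si](C)(C)C(C)(C)C)oc(C)c1N1CCC[C@@H]1C(=O)O[Si](C)(C)C(C)(C)C
F2 | step 6 | (1R,4R) 7-oxabicyclo[2.2.1]hepta-2,5-diene adduct of F1 and 11: C1 OTBS, C2 OMe, C3 N of the D-proline silyl ester, C4 Me, C5 3,5-dimethoxyphenyl, C6 CO2tBu | C[C@]12O[C@](O[Si](C)(C)C(C)(C)C)(C(OC)=C1N3CCC[C@@H]3C(=O)O[Si](C)(C)C(C)(C)C)C(C(=O)OC(C)(C)C)=C2c4cc(OC)cc(OC)c4
F3 | step 7 | Barton ester of 14 (2-thioxopyridin-1(2H)-yl ester of the proline carboxyl) | COC1=C(N2CCC[C@@H]2C(=O)ON2C=CC=CC2=S)[C@@](O)(C)C(c2cc(OC)cc(OC)c2)=C(C(=O)OC(C)(C)C)C1=O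
F4 | step 7 | 2'-(pyridin-2-ylthio)pyrrolidine N,S-acetal of the ring C quinol (both C2' epimers) | COC1=C(N2CCCC2Sc2ccccn2)[C@@](O)(C)C(c2cc(OC)cc(OC)c2)=C(C(=O)OC(C)(C)C)C1=O
F5 | step 10 | 8aH-trienone from electrocyclisation of 20 (C10=C10a, C4a=C4b, C8a sp3, ring A not yet aromatic) | COC1=C2N3CCC[C@@H]3O[C@]2(C)C2=C3C=C(OC)C=C(OC)C3C(=O)C=C2C1=O
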